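**Retrosynth­etic overview**
- Target **1** ⇐ desilylation and C8‑OH oxidation of a macrocyclic carbinol made by Ni/Cr (NHK) closure of C8–C9. This is the only ring (11‑membered carbocycle) and it is formed last.
- Key step: the C5–C8 (E)-γ‑oxo‑enal arm is unmasked by oxidative dearomatization of a 2‑furyl group, with furan (**2**) acting as a latent (E)-4‑oxobut‑2‑enal. Furan C2 becomes the C5 ketone and furan C5 becomes C8 (as its acetal); Felkin methyl addition then sets C5.
- C4 ⇐ catalytic asymmetric addition of 2‑furylzinc to an enal.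
- C1 (quaternary) ⇐ Cu–NHC enantioselective allylic substitution of geranyl phosphate (from geraniol **3**) with alkenylboronate **4**. The new vinyl group is then converted to the C10 aldehyde and the (Z)-C9 iodoalkene.
- The senecioate (from acid **5**) is installed before the dearomatization, so it is the only group ever placed on the C4 oxygen.

Assumption: ring atoms are numbered C1 (quaternary C) –C2=C3–C4(O‑ester)–C5(Me)(OH)–C6=C7–C8(=O)–C9(CH2OH)=C10–C11. The target is (1S,4R,5R; 2E,6E, C8/C11 cis) in this numbering. The sense of induction of each chiral catalyst is matched by choosing the ligand enantiomer.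

**Step 1**
Reactants: **3** geraniol
Product: **6** geranyl diethyl phosphate
Conditions: ClP(O)(OEt)2, pyridine, DMAP (cat.), CH2Cl2, 0 °C
Reagents that add atoms: diethyl chlorophosphate, CCOP(=O)(Cl)OCC
Why: O‑phosphorylation of the primary allylic alcohol gives the leaving group needed for Cu‑catalysed SN2′ substitution, with the (E)-trisubstituted olefin untouched.

**Step 2**
Reactants: **6**; **4** (E)-3,3‑diethoxyprop‑1‑enyl‑B(pin)
Product: **7** (2E,4S)-1,1‑diethoxy‑4‑ethenyl‑4,8‑dimethylnona‑2,7‑diene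
Conditions: CuCl (5 mol %), chiral sulfonate‑bearing imidazolinium salt (5.5 mol %, enantiomer giving 4S), NaOMe (1.5 equiv), THF, 60 °C; neutral work‑up
Reagents that add atoms: **4**, CCOC(OCC)/C=C/B1OC(C)(C)C(C)(C)O1
Why: Cu–NHC enantioselective allylic substitution (Hoveyda type): the alkenyl‑Cu formed by B→Cu transmetalation attacks the γ‑carbon SN2′, creating the C1 quaternary centre (S) under catalyst control with retention of the (E)-alkenyl geometry.

**Step 3**
Reactants: **7**
Product: **8** (3S,4E)-6,6‑diethoxy‑3‑methyl‑3‑(4‑methylpent‑3‑en‑1‑yl)hex‑4‑enal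
Conditions: 9‑BBN, THF, 0 °C → rt; then NMO (excess), TPAP (5 mol %), 4 Å MS, CH2Cl2
Reagents that add atoms: N‑methylmorpholine N‑oxide, C[N+]1([O-])CCOCC1
Why: Anti‑Markovnikov hydroboration by 9‑BBN is selective for the monosubstituted vinyl group (the 1,2‑di‑ and trisubstituted olefins are far slower), and one‑pot NMO/TPAP oxidation of the alkylborane gives the C10 aldehyde.

**Step 4**
Reactants: **8**; **9** ethyl (triphenylphosphoranylidene)acetate
Product: **10** ethyl (2Z,5S,6E)-8,8‑diethoxy‑2‑iodo‑5‑methyl‑5‑(4‑methylpent‑3‑en‑1‑yl)octa‑2,6‑dienoate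
Conditions: **9**, NIS, K2CO3, CH2Cl2, −20 °C (forms Ph3P=C(I)CO2Et in situ); then **8**, → rt
Reagents that add atoms: **9**, CCOC(=O)C=P(c1ccccc1)(c1ccccc1)c1ccccc1; N‑iodosuccinimide, O=C1CCC(=O)N1I
Why: Tandem ylide iodination and stabilised Wittig olefination places the ester trans to the chain, so iodine is cis to C11 (Z), which is the C9=C10 geometry needed once iodine is replaced by C8.

**Step 5**
Reactants: **10**
Product: **11** (2E,4S,6Z)-8‑hydroxy‑7‑iodo‑4‑methyl‑4‑(4‑methylpent‑3‑en‑1‑yl)octa‑2,6‑dienal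
Conditions: DIBAL‑H (2.2 equiv), CH2Cl2, −78 °C; then 10 % aq. tartaric acid/THF, rt, 30 min
Reagents that add atoms: water, O (aldehyde oxygen from acetal hydrolysis)
Why: DIBAL 1,2‑reduction of the α‑iodo enoate gives the allylic alcohol with the vinyl iodide intact, and the mildly acidic work‑up hydrolyses the labile α,β‑unsaturated diethyl acetal to the (E)-enal.

**Step 6**
Reactants: **11**
Product: **12** (2E,4S,6Z)-8‑[(tert‑butyldiphenylsilyl)oxy]‑7‑iodo‑4‑methyl‑4‑(4‑methylpent‑3‑en‑1‑yl)octa‑2,6‑dienal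
Conditions: TBDPSCl, imidazole, CH2Cl2, 0 °C → rt
Reagents that add atoms: TBDPSCl, CC(C)(C)[Si](Cl)(c1ccccc1)c1ccccc1
Why: Silylation of the primary allylic alcohol with an acid‑stable group that survives the later acidic methanol and acetal hydrolysis and leaves C4–OH as the only acylation site.

**Step 7**
Reactants: **12**; **2** furan
Product: **13** (1R,2E,4S,6Z)-8‑[(tert‑butyldiphenylsilyl)oxy]‑1‑(furan‑2‑yl)‑7‑iodo‑4‑methyl‑4‑(4‑methylpent‑3‑en‑1‑yl)octa‑2,6‑dien‑1‑ol
Conditions: **2**, n‑BuLi, THF, 0 °C; ZnCl2 then n‑BuLi (gives 2‑furyl(butyl)zinc); TEEDA; (−)-MIB (10 mol %), PhMe, −10 °C; then **12**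
Reagents that add atoms: **2**, c1ccoc1
Why: MIB‑catalysed asymmetric heteroaryl‑zinc 1,2‑addition (Walsh type) delivers furyl to the Si face of the enal, setting C4 as R under catalyst control; the vinyl iodide and silyl ether are inert to organozinc. The face assignment assumes (−)-MIB behaves as it does with Et2Zn/ArCHO; the (+)-ligand is used if the sense is reversed.

**Step 8**
Reactants: **13**; **5** 3‑methylbut‑2‑enoic acid
Product: **14** (1R,2E,4S,6Z)-8‑[(tert‑butyldiphenylsilyl)oxy]‑1‑(furan‑2‑yl)‑7‑iodo‑4‑methyl‑4‑(4‑methylpent‑3‑en‑1‑yl)octa‑2,6‑dien‑1‑yl 3‑methylbut‑2‑enoate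
Conditions: **5**, EDC·HCl, DMAP, CH2Cl2, 0 °C
Reagents that add atoms: **5**, CC(C)=CC(=O)O
Why: Steglich esterification under neutral conditions acylates the sole free hydroxyl with retention at C4 and avoids ionising the furfuryl/allylic carbinol; the ester also blocks Achmatowicz cyclisation in the next step.

**Step 9 (key step)**
Reactants: **14**
Product: **15** (2E,5R,6E,8S,10Z)-12‑[(tert‑butyldiphenylsilyl)oxy]‑11‑iodo‑1,1‑dimethoxy‑8‑methyl‑8‑(4‑methylpent‑3‑en‑1‑yl)‑4‑oxododeca‑2,6,10‑trien‑5‑yl 3‑methylbut‑2‑enoate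
Conditions: NBS (1.05 equiv), NaHCO3, MeOH/CH2Cl2, −40 °C; then PPTS (cat.), MeOH, 0 °C → rt; aq. NaHCO3
Reagents that add atoms: methanol, CO (both OMe groups; NBS leaves no atoms)
Why: Oxidative dearomatization (Clauson‑Kaas 2,5‑dimethoxylation, then acid‑mediated ring opening and Z→E equilibration) converts the furan in one operation into the free C5 ketone, the (E)-C6=C7 olefin and C8 as its dimethyl acetal. The 2‑alkylfuran should out‑compete the trisubstituted olefin for Br+, and the aldehyde rather than the deactivated α‑acyloxy ketone ends up as the acetal at equilibrium.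

**Step 10**
Reactants: **15**
Product: **16** (2E,4R,5R,6E,8S,10Z)-12‑[(tert‑butyldiphenylsilyl)oxy]‑4‑hydroxy‑11‑iodo‑4,8‑dimethyl‑8‑(4‑methylpent‑3‑en‑1‑yl)‑1‑oxododeca‑2,6,10‑trien‑5‑yl 3‑methylbut‑2‑enoate
Conditions: MeLi/CeCl3 (pre‑formed MeCeCl2), THF, −78 °C; then 5 % aq. citric acid/THF, rt, 1 h
Reagents that add atoms: methyllithium, [Li]C; water, O (aldehyde oxygen)
Why: Organocerium 1,2‑addition (Imamoto) to the acyclic α‑acyloxy enone follows polar Felkin–Anh control (C4–O anti to the incoming methyl, H rather than the alkenyl arm beside the trajectory), giving the 4,5‑syn diol pattern, i.e. C5 = R. The non‑basic reagent avoids enolising C4–H and spares the ester, acetal and vinyl iodide, and the mild acid then releases the (E)-γ‑hydroxy enal.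

**Step 11**
Reactants: **16**
Product: **17** (1R,2R,3E,6Z,9S,10E)-6‑{[(tert‑butyldiphenylsilyl)oxy]methyl}‑2,5‑dihydroxy‑2,9‑dimethyl‑9‑(4‑methylpent‑3‑en‑1‑yl)cycloundeca‑3,6,10‑trien‑1‑yl 3‑methylbut‑2‑enoate (C5‑carbinol epimers, ring numbering)
Conditions: CrCl2 (8 equiv), NiCl2 (2 mol % of Cr), DMSO/THF, 2 mM (syringe pump), rt
Reagents that add atoms: none
Why: Nozaki–Hiyama–Kishi macrocyclisation: the alkenyl‑Cr(III) formed with retention of the Z geometry adds only to the aldehyde, closing the 11‑membered ring at C8–C9; the new carbinol configuration is irrelevant.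

**Step 12**
Reactants: **17**
Product: **18** (1R,2R,3E,6Z,9S,10E)-6‑{[(tert‑butyldiphenylsilyl)oxy]methyl}‑2‑hydroxy‑2,9‑dimethyl‑9‑(4‑methylpent‑3‑en‑1‑yl)‑5‑oxocycloundeca‑3,6,10‑trien‑1‑yl 3‑methylbut‑2‑enoate
Conditions: Dess–Martin periodinane, NaHCO3, CH2Cl2, 0 °C
Reagents that add atoms: none
Why: Dess–Martin oxidation of the bis‑allylic secondary alcohol gives the cross‑conjugated dienone; the tertiary alcohol, ester and silyl ether are unaffected.

**Step 13**
Reactants: **18**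
Product: **1** (target)
Conditions: HF·pyridine, pyridine, THF, 0 °C → rt
Reagents that add atoms: none
Why: Buffered fluoride desilylation frees the primary allylic alcohol without the basic conditions that could cause acyl migration from C4–O to C5–O or conjugate addition to the dienone.

**Compound list**
1 | (1R,2R,3E,6Z,9S,10E)-2‑hydroxy‑6‑(hydroxymethyl)‑2,9‑dimethyl‑9‑(4‑methylpent‑3‑en‑1‑yl)‑5‑oxocycloundeca‑3,6,10‑trien‑1‑yl 3‑methylbut‑2‑enoate | CC(C)=CCC[C@]1(C)/C=C/[C@@H](OC(=O)C=C(C)C)[C@](C)(O)/C=C/C(=O)/C(CO)=C\C1 | target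
2 | furan | c1ccoc1 | starting material
3 | geraniol | CC(C)=CCC/C(C)=C/CO | starting material
4 | (E)-2‑(3,3‑diethoxyprop‑1‑en‑1‑yl)‑4,4,5,5‑tetramethyl‑1,3,2‑dioxaborolane | CCOC(OCC)/C=C/B1OC(C)(C)C(C)(C)O1 | starting material
5 | 3‑methylbut‑2‑enoic acid (senecioic acid) | CC(C)=CC(=O)O | starting material
6 | geranyl diethyl phosphate | CC(C)=CCC/C(C)=C/COP(=O)(OCC)OCC | intermediate
7 | (2E,4S)-1,1‑diethoxy‑4‑ethenyl‑4,8‑dimethylnona‑2,7‑diene | CC(C)=CCC[C@](C=C)(C)/C=C/C(OCC)OCC | intermediate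
8 | (3S,4E)-6,6‑diethoxy‑3‑methyl‑3‑(4‑methylpent‑3‑en‑1‑yl)hex‑4‑enal | CC(C)=CCC[C@](CC=O)(C)/C=C/C(OCC)OCC | intermediate
9 | ethyl (triphenylphosphoranylidene)acetate | CCOC(=O)C=P(c1ccccc1)(c1ccccc1)c1ccccc1 | starting material
10 | ethyl (2Z,5S,6E)-8,8‑diethoxy‑2‑iodo‑5‑methyl‑5‑(4‑methylpent‑3‑en‑1‑yl)octa‑2,6‑dienoate | CC(C)=CCC[C@](C/C=C(I)/C(=O)OCC)(C)/C=C/C(OCC)OCC | intermediate
11 | (2E,4S,6Z)-8‑hydroxy‑7‑iodo‑4‑methyl‑4‑(4‑methylpent‑3‑en‑1‑yl)octa‑2,6‑dienal | CC(C)=CCC[C@](C/C=C(I)/CO)(C)/C=C/C=O | intermediate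
12 | (2E,4S,6Z)-8‑[(tert‑butyldiphenylsilyl)oxy]‑7‑iodo‑4‑methyl‑4‑(4‑methylpent‑3‑en‑1‑yl)octa‑2,6‑dienal | CC(C)=CCC[C@](C/C=C(I)/CO[Si](c1ccccc1)(c1ccccc1)C(C)(C)C)(C)/C=C/C=O | intermediate
13 | (1R,2E,4S,6Z)-8‑[(tert‑butyldiphenylsilyl)oxy]‑1‑(furan‑2‑yl)‑7‑iodo‑4‑methyl‑4‑(4‑methylpent‑3‑en‑1‑yl)octa‑2,6‑dien‑1‑ol | CC(C)=CCC[C@](C/C=C(I)/CO[Si](c1ccccc1)(c1ccccc1)C(C)(C)C)(C)/C=C/[C@@H](O)c1ccco1 | intermediate
14 | 3‑methylbut‑2‑enoate ester of 13 | CC(C)=CCC[C@](C/C=C(I)/CO[Si](c1ccccc1)(c1ccccc1)C(C)(C)C)(C)/C=C/[C@@H](OC(=O)C=C(C)C)c1ccco1 | intermediate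
15 | (2E,5R,6E,8S,10Z)-12‑[(tert‑butyldiphenylsilyl)oxy]‑11‑iodo‑1,1‑dimethoxy‑8‑methyl‑8‑(4‑methylpent‑3‑en‑1‑yl)‑4‑oxododeca‑2,6,10‑trien‑5‑yl 3‑methylbut‑2‑enoate | CC(C)=CCC[C@](C/C=C(I)/CO[Si](c1ccccc1)(c1ccccc1)C(C)(C)C)(C)/C=C/[C@@H](OC(=O)C=C(C)C)C(=O)/C=C/C(OC)OC | intermediate
16 | (2E,4R,5R,6E,8S,10Z)-12‑[(tert‑butyldiphenylsilyl)oxy]‑4‑hydroxy‑11‑iodo‑4,8‑dimethyl‑8‑(4‑methylpent‑3‑en‑1‑yl)‑1‑oxododeca‑2,6,10‑trien‑5‑yl 3‑methylbut‑2‑enoate | CC(C)=CCC[C@](C/C=C(I)/CO[Si](c1ccccc1)(c1ccccc1)C(C)(C)C)(C)/C=C/[C@@H](OC(=O)C=C(C)C)[C@](C)(O)/C=C/C=O | intermediate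
17 | macrocyclic C8 carbinol (epimer mixture), primary OH as TBDPS ether | CC(C)=CCC[C@]1(C)/C=C/[C@@H](OC(=O)C=C(C)C)[C@](C)(O)/C=C/C(O)/C(CO[Si](c2ccccc2)(c2ccccc2)C(C)(C)C)=C\C1 | intermediate
18 | TBDPS ether of the target | CC(C)=CCC[C@]1(C)/C=C/[C@@H](OC(=O)C=C(C)C)[C@](C)(O)/C=C/C(=O)/C(CO[Si](c2ccccc2)(c2ccccc2)C(C)(C)C)=C\C1 | intermediate

**Totals**
Total steps: 13. Longest linear sequence: 13 (geraniol **3** → **1**); **2**, **4**, **5** and **9** are used as purchased.

**Three steps most likely to fail, with fallbacks**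
1. Step 9 (dearomatization). Risks are bromination of the homoprenyl olefin, incomplete Z→E/acetal differentiation, and epimerisation at the now α‑keto C4. Fallback: replace electrophilic halogenation by [4+2] photooxygenation of the furan (O2, rose bengal, hν, MeOH, −78 °C; Me2S; cat. I2) to the free (E)-4‑oxo‑enal, and distinguish the two carbonyls by transient Ti(NEt2)4 masking of the aldehyde during methylation instead of an isolated acetal.
2. Step 10 (C5 methylation). Risks are modest Felkin selectivity with the α‑acyloxy group, enolisation, or acyl migration to the new tertiary alkoxide. Fallback: change the controlling group, carrying C4–O as a TIPS ether from step 8 (stronger non‑chelation bias, no acyl transfer), methylating with MeTi(OiPr)3, and moving the senecioylation to after ring closure by selective removal of the C4 silyl ether (two extra steps).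
3. Step 11 (NHK closure of a strained 11‑membered triene; possible Cr(II) side reactions). Fallback: close the same bond by acylative Pd coupling. Pinnick‑oxidise **16** to the acid, form the thioester, convert the vinyl iodide to the vinylstannane, and cyclise by intramolecular Liebeskind–Srogl/acyl‑Stille coupling, which gives ketone **18** directly and removes step 12.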